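**Plan**

- **Feature:** in flavanone numbering (ring C = O1, C2, C3, C4, C4a, C8a; second unit double-primed), the chain O1–C2–C3–C3''–C2''–O1'' carries a meso tetrad. If O1 and O1'' are replaced by two doubly bonded carbons, the chain becomes a cyclohexene bearing aryl, aroyl, aroyl, aryl all cis, which is an endo Diels–Alder adduct.
- **Cuts:** first O1–C8a and O1''–C8a'' (SNAr on ortho-fluoroaryl ketones). Each oxygen then goes back to a formyl carbon (Baeyer–Villiger) and the two formyl carbons go back to C=C (ozonolysis). Last, C2–C3 and C2''–C3'' are cut (retro-[4+2]); C3–C3'' is the dienophile double bond.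
- **Forward:** the diene (two steps) and the Z-enedione (two steps) give the carbocycle. The carbocycle is opened and its two alkene carbons are exchanged for oxygen. Both rings C then close in one flask and four benzyl ethers are removed. Rings A and B are bought.
- **Stereochemistry:** all four centres come from the cycloaddition. The E,E-diene sets C2/C2'', the Z-dienophile sets C3/C3'', and endo approach sets C2/C3 and C2''/C3''. Baeyer–Villiger migration retains C2 and C2''.
- **Cis to trans:** aryl/aroyl cis on the carbocycle reads as 2,3-trans on ring C, because at C3 the ring bond and the substituent change roles (C3'' is in the carbocycle, C4 is in ring C).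

Key step: step 5

Remark: the SMILES decodes as (2S,3R,2''R,3''S), the achiral meso form with both rings C 2,3-trans, so only relative configuration has to be controlled. Compounds 1, 2, 4, 6 and 7 are taken as catalogue chemicals.

**Step 1**
Reactants: 1 4-(benzyloxy)benzaldehyde; 2 (triphenylphosphoranylidene)acetaldehyde
Product: 3 (E)-3-[4-(benzyloxy)phenyl]prop-2-enal
Conditions: 2 (1.0 equiv), toluene, 90 °C
Reagents that add atoms: none
Why: Wittig olefination with the stabilised formyl ylide should give the E-enal, and keeping the ylide as the limiting partner should hold back a second homologation.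

**Step 2**
Reactants: 3 (E)-3-[4-(benzyloxy)phenyl]prop-2-enal; 4 diethyl [4-(benzyloxy)benzyl]phosphonate
Product: 5 (1E,3E)-1,4-bis[4-(benzyloxy)phenyl]buta-1,3-diene
Conditions: KOtBu (added last), THF, 0 °C to rt; recrystallisation
Reagents that add atoms: none
Why: Horner–Wadsworth–Emmons olefination of a benzylic phosphonate with a non-enolisable enal is reliably E-selective, so the new alkene should join the existing E-alkene to give the crystalline E,E-diene.

**Step 3**
Reactants: 6 2,5-dibromofuran; 7 [4-(benzyloxy)-2-fluorophenyl]boronic acid (2.3 equiv)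
Product: 8 2,5-bis[4-(benzyloxy)-2-fluorophenyl]furan
Conditions: Pd(PPh3)4 (5 mol %), aq. K2CO3, 1,4-dioxane, 85 °C
Reagents that add atoms: none
Why: Double Suzuki–Miyaura coupling at the two activated alpha C–Br bonds of furan is a standard entry to 2,5-diarylfurans and leaves aryl fluorides and benzyl ethers untouched.

**Step 4**
Reactants: 8 2,5-bis[4-(benzyloxy)-2-fluorophenyl]furan
Product: 9 (Z)-1,4-bis[4-(benzyloxy)-2-fluorophenyl]but-2-ene-1,4-dione
Conditions: mCPBA (1.1 equiv), CH2Cl2, 0 °C; cold aq. NaHCO3 wash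
Reagents that add atoms: mCPBA, O=C(OO)c1cccc(Cl)c1
Why: Peracid epoxidation of the electron-rich furan followed by spontaneous ring opening (oxidative furan opening) should give the enedione, whose Z geometry is inherited from the ring.

**Step 5**
Reactants: 5 (1E,3E)-1,4-bis[4-(benzyloxy)phenyl]buta-1,3-diene; 9 (Z)-1,4-bis[4-(benzyloxy)-2-fluorophenyl]but-2-ene-1,4-dione
Product: 10 meso all-cis-(3R,4R,5S,6S)-4,5-bis[4-(benzyloxy)-2-fluorobenzoyl]-3,6-bis[4-(benzyloxy)phenyl]cyclohexene
Conditions: toluene (concentrated), BHT (cat.), 110 °C, sealed tube, Ar, acid- and nucleophile-free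
Reagents that add atoms: none
Why: A thermal, concerted, suprafacial [4+2] cycloaddition of normal electron demand joins the termini of s-cis diene 5 (HOMO raised by two para-alkoxyaryl groups) to the alkene carbons of enedione 9 (LUMO lowered by two aroyl groups), forming the future C2–C3 and C2''–C3'' bonds together. The closest known reactions are the Diels–Alder additions of (E,E)-1,4-diphenylbutadiene to maleic anhydride and to 1,2-dibenzoylethylenes, which give 3,6-diaryl-4,5-diacylcyclohexenes. The single ring closed is the six-membered carbocycle, formed in the [4+2] cycloaddition mode with both new sigma bonds in it. The aryl-bearing centres (future C2, C2'') are cis to each other because both aryl groups sit outside on the E,E-diene, the aroyl-bearing centres (future C3, C3'') are cis to each other because the Z geometry of 9 is conserved, and each aryl is cis to its neighbouring aroyl because the carbonyl groups lie under the diene in the endo transition state. The step needs endo over exo selectivity and a dienophile that does not drift to the E form; carbonyl–diene secondary overlap favours endo, and the electron-rich diene should allow a neutral medium and a temperature at which 9 holds its geometry. Both partners are symmetric and the adduct is meso, so no regio- or enantioselectivity has to be controlled.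

**Step 6**
Reactants: 10 all-cis cyclohexene adduct
Product: 12 meso-(2R,3R,4S,5S)-3,4-bis[4-(benzyloxy)-2-fluorobenzoyl]-2,5-bis[4-(benzyloxy)phenyl]hexanedial, via ozonide 11 (not isolated)
Conditions: O3, CH2Cl2, −78 °C, Sudan Red 7B end-point; then Me2S, −78 °C to rt; aqueous wash, used without chromatography
Reagents that add atoms: ozone, [O-][O+]=O
Why: Criegee ozonolysis should attack the only C=C bond far faster than the alkoxyarenes or benzyl ethers, from the open face opposite the four cis substituents, and neutral Me2S reduction of ozonide 11 leaves the four stereocentres untouched.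

**Step 7**
Reactants: 12 meso dialdehyde
Product: 13 meso-(1R,2S,3R,4S)-2,3-bis[4-(benzyloxy)-2-fluorobenzoyl]-1,4-bis[4-(benzyloxy)phenyl]butane-1,4-diyl diformate
Conditions: mCPBA (2.5 equiv), CH2Cl2, 0 °C to rt
Reagents that add atoms: mCPBA, O=C(OO)c1cccc(Cl)c1
Why: Baeyer–Villiger oxidation of alpha-branched aldehydes gives formates because the secondary para-alkoxybenzylic carbon migrates in the Criegee adduct in preference to hydride, the migration retains configuration at C2 and C2'', and the conjugated aryl ketones add peracid far more slowly than the aldehydes.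

**Step 8**
Reactants: 13 meso bis-formate
Product: 15 meso-(2S,3R,2''R,3''S)-7,7''-bis(benzyloxy)-2,2''-bis[4-(benzyloxy)phenyl]-3,3''-bichromane-4,4''-dione, via diol 14 (not isolated)
Conditions: K2CO3 (5 equiv), MeOH–THF, 0 °C to 40 °C
Reagents that add atoms: none
Why: Carbonate-promoted transesterification removes both formates, each freed benzylic alkoxide then displaces the fluoride ortho to its own beta-carbonyl by intramolecular SNAr to a six-membered ring (attack on the other aryl ring would need a seven-membered one), the C2–O bonds are never broken, and any base-induced epimerisation at C3 or C3'' should converge on the wanted diequatorial 2,3-trans arrangement.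

**Step 9**
Reactants: 15 tetrabenzyl biflavanone
Product: 16 (2S,3R,2''R,3''S)-7,7''-dihydroxy-2,2''-bis(4-hydroxyphenyl)-3,3''-bichromane-4,4''-dione (CNP0231820.1)
Conditions: H2 (1 atm), 10% Pd/C, THF–MeOH, rt
Reagents that add atoms: none
Why: Catalytic hydrogenolysis cleaves the four primary benzyl aryl ethers much faster than the hindered secondary C2–O1 bonds or the aryl ketones, as is routine for benzyl-protected flavanones, and touches no stereocentre.

**Compound list**

1 | 4-(benzyloxy)benzaldehyde | O=Cc1ccc(OCc2ccccc2)cc1 | starting material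
2 | (triphenylphosphoranylidene)acetaldehyde | O=CC=P(c1ccccc1)(c1ccccc1)c1ccccc1 | starting material
3 | (E)-3-[4-(benzyloxy)phenyl]prop-2-enal | O=C/C=C/c1ccc(OCc2ccccc2)cc1 | intermediate
4 | diethyl [4-(benzyloxy)benzyl]phosphonate | CCOP(=O)(Cc1ccc(OCc2ccccc2)cc1)OCC | starting material
5 | (1E,3E)-1,4-bis[4-(benzyloxy)phenyl]buta-1,3-diene | C(Oc1ccc(/C=C/C=C/c2ccc(OCc3ccccc3)cc2)cc1)c1ccccc1 | intermediate
6 | 2,5-dibromofuran | Brc1ccc(Br)o1 | starting material
7 | [4-(benzyloxy)-2-fluorophenyl]boronic acid | OB(O)c1ccc(OCc2ccccc2)cc1F | starting material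
8 | 2,5-bis[4-(benzyloxy)-2-fluorophenyl]furan | Fc1cc(OCc2ccccc2)ccc1-c1ccc(o1)-c1ccc(OCc2ccccc2)cc1F | intermediate
9 | (Z)-1,4-bis[4-(benzyloxy)-2-fluorophenyl]but-2-ene-1,4-dione | O=C(/C=C\C(=O)c1ccc(OCc2ccccc2)cc1F)c1ccc(OCc2ccccc2)cc1F | intermediate
10 | meso all-cis-(3R,4R,5S,6S)-4,5-bis[4-(benzyloxy)-2-fluorobenzoyl]-3,6-bis[4-(benzyloxy)phenyl]cyclohexene | C1=C[C@H](c2ccc(OCc3ccccc3)cc2)[C@H](C(=O)c2ccc(OCc3ccccc3)cc2F)[C@H](C(=O)c2ccc(OCc3ccccc3)cc2F)[C@@H]1c1ccc(OCc2ccccc2)cc1 | intermediate
11 | secondary ozonide of 10, drawn as the monomeric 2,5-diaryl-3,4-diaroyl-7,8,9-trioxabicyclo[4.2.1]nonane (four carbon centres as in 10, acetal carbons undefined) | O1OC2OC1[C@H](c1ccc(OCc3ccccc3)cc1)[C@H](C(=O)c1ccc(OCc3ccccc3)cc1F)[C@H](C(=O)c1ccc(OCc3ccccc3)cc1F)[C@@H]2c1ccc(OCc2ccccc2)cc1 | intermediate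
12 | meso-(2R,3R,4S,5S)-3,4-bis[4-(benzyloxy)-2-fluorobenzoyl]-2,5-bis[4-(benzyloxy)phenyl]hexanedial | O=C[C@H](c1ccc(OCc2ccccc2)cc1)[C@H](C(=O)c1ccc(OCc2ccccc2)cc1F)[C@H](C(=O)c1ccc(OCc2ccccc2)cc1F)[C@@H](C=O)c1ccc(OCc2ccccc2)cc1 | intermediate
13 | meso-(1R,2S,3R,4S)-2,3-bis[4-(benzyloxy)-2-fluorobenzoyl]-1,4-bis[4-(benzyloxy)phenyl]butane-1,4-diyl diformate | O=CO[C@H](c1ccc(OCc2ccccc2)cc1)[C@H](C(=O)c1ccc(OCc2ccccc2)cc1F)[C@H](C(=O)c1ccc(OCc2ccccc2)cc1F)[C@@H](OC=O)c1ccc(OCc2ccccc2)cc1 | intermediate
14 | meso-(1R,2S,3R,4S)-2,3-bis[4-(benzyloxy)-2-fluorobenzoyl]-1,4-bis[4-(benzyloxy)phenyl]butane-1,4-diol | O[C@H](c1ccc(OCc2ccccc2)cc1)[C@H](C(=O)c1ccc(OCc2ccccc2)cc1F)[C@H](C(=O)c1ccc(OCc2ccccc2)cc1F)[C@@H](O)c1ccc(OCc2ccccc2)cc1 | intermediate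
15 | meso-(2S,3R,2''R,3''S)-7,7''-bis(benzyloxy)-2,2''-bis[4-(benzyloxy)phenyl]-3,3''-bichromane-4,4''-dione | O=C1c2ccc(OCc3ccccc3)cc2O[C@H](c2ccc(OCc3ccccc3)cc2)[C@H]1[C@@H]1C(=O)c2ccc(OCc3ccccc3)cc2O[C@H]1c1ccc(OCc2ccccc2)cc1 | intermediate
16 | (2S,3R,2''R,3''S)-7,7''-dihydroxy-2,2''-bis(4-hydroxyphenyl)-3,3''-bichromane-4,4''-dione | O=C1c2ccc(O)cc2O[C@H](c2ccc(O)cc2)[C@H]1[C@@H]1C(=O)c2ccc(O)cc2O[C@H]1c1ccc(O)cc1 | target

**Total step count:** 9. **Longest linear sequence:** 7 (steps 1, 2, 5–9 or steps 3, 4, 5–9).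

**Steps most likely to fail**

**Step 5.** The twisted Z-enedione may add too slowly. It may also drift to the E form before it adds, or the endo preference may erode.

The fallback sets out from 9 (with diene 5) and comes back at 15.
- Compound 9 is isomerised on purpose with a trace of iodine in warm chloroform to the planar, more reactive (E)-1,4-bis[4-(benzyloxy)-2-fluorophenyl]but-2-ene-1,4-dione F1.
- Its Diels–Alder addition to 5 in hot toluene can give only one racemic diastereomer, the 3,6-cis-diaryl-4,5-trans-diaroyl cyclohexene F2, because one aroyl group must be endo and the other exo.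
- The operations of steps 6 to 8 then lead through the ozonide F3, the dialdehyde F4, the bis-formate F5 and the diol F6 to the 2,3-trans-2'',3''-cis biflavanone tetrabenzyl ether F7.
- C2 and C2'' still carry the relation set by the E,E-diene, and the misplaced centre C3'' is alpha to a ketone. DBU in CH2Cl2 (or longer exposure to K2CO3 in MeOH) should epimerise it through the enolate to the diequatorial trans form, which is 15.

Control thus moves from kinetic endo/Z selectivity to thermodynamic control at an enolisable centre.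

**Step 7.** Three processes threaten this step:
- enolisation of the alpha-aryl aldehydes before oxidation, which would lose C2/C2'' configuration;
- hydride migration instead of carbon migration;
- intramolecular aldol closure of the 1,6-dialdehyde.

The fallback sets out from 12 and comes back at 14.
- Pinnick oxidation (NaClO2, NaH2PO4, 2-methylbut-2-ene, tBuOH–water) quickly converts the labile aldehydes into the configurationally sturdier diacid F8.
- Coupling with mCPBA by N,N'-dicyclohexylcarbodiimide in CH2Cl2 at 0 °C gives the bis(acyl 3-chlorobenzoyl peroxide) F9.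
- Warming in MeCN brings about the ionic carboxy-inversion rearrangement. The benzylic carbon moves from carbon to oxygen with retention and gives the bis(3-chlorobenzoyl carbonate) F10.
- K2CO3 in MeOH strips the mixed carbonates to diol 14, which closes to 15 in the same flask as in step 8.

**Step 8.** Retro-aldol fragmentation or E1cB dehydration of the beta-alkoxide ketone may outrun the SNAr closure. Methoxide may also displace fluoride.

The fallback sets out from 13 and comes back at 15.
- The formates are removed with KHCO3 in aqueous MeOH at 0 °C, a medium too weakly basic for ring closure or aldol reversal, and diol 14 is isolated.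
- TMSCl and imidazole in CH2Cl2 give the bis(trimethylsilyl) ether F11.
- Catalytic CsF in dry DMF then starts a fluoride-relay SNAr. Each ring closure releases the fluoride that desilylates the next ether, and silicon leaves as Me3SiF.

No stoichiometric base is present, and only a trace of alkoxide exists at any time.

**Further compounds**

F1 | step 5 | (E)-1,4-bis[4-(benzyloxy)-2-fluorophenyl]but-2-ene-1,4-dione | O=C(/C=C/C(=O)c1ccc(OCc2ccccc2)cc1F)c1ccc(OCc2ccccc2)cc1F
F2 | step 5 | rac-3,4-cis-4,5-trans-5,6-trans-4,5-bis[4-(benzyloxy)-2-fluorobenzoyl]-3,6-bis[4-(benzyloxy)phenyl]cyclohexene (one enantiomer drawn) | C1=C[C@H](c2ccc(OCc3ccccc3)cc2)[C@H](C(=O)c2ccc(OCc3ccccc3)cc2F)[C@@H](C(=O)c2ccc(OCc3ccccc3)cc2F)[C@@H]1c1ccc(OCc2ccccc2)cc1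
F3 | step 5 | secondary ozonide of F2 (acetal carbons undefined) | O1OC2OC1[C@H](c1ccc(OCc3ccccc3)cc1)[C@H](C(=O)c1ccc(OCc3ccccc3)cc1F)[C@@H](C(=O)c1ccc(OCc3ccccc3)cc1F)[C@@H]2c1ccc(OCc2ccccc2)cc1
F4 | step 5 | rac-3,4-bis[4-(benzyloxy)-2-fluorobenzoyl]-2,5-bis[4-(benzyloxy)phenyl]hexanedial, C4 epimer of 12 | O=C[C@H](c1ccc(OCc2ccccc2)cc1)[C@H](C(=O)c1ccc(OCc2ccccc2)cc1F)[C@@H](C(=O)c1ccc(OCc2ccccc2)cc1F)[C@@H](C=O)c1ccc(OCc2ccccc2)cc1
F5 | step 5 | rac-bis-formate, C3 epimer of 13 | O=CO[C@H](c1ccc(OCc2ccccc2)cc1)[C@H](C(=O)c1ccc(OCc2ccccc2)cc1F)[C@@H](C(=O)c1ccc(OCc2ccccc2)cc1F)[C@@H](OC=O)c1ccc(OCc2ccccc2)cc1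
F6 | step 5 | rac-diol, C3 epimer of 14 | O[C@H](c1ccc(OCc2ccccc2)cc1)[C@H](C(=O)c1ccc(OCc2ccccc2)cc1F)[C@@H](C(=O)c1ccc(OCc2ccccc2)cc1F)[C@@H](O)c1ccc(OCc2ccccc2)cc1
F7 | step 5 | rac-(2S,3R,2''R,3''R)-7,7''-bis(benzyloxy)-2,2''-bis[4-(benzyloxy)phenyl]-3,3''-bichromane-4,4''-dione (2,3-trans, 2'',3''-cis) | O=C1c2ccc(OCc3ccccc3)cc2O[C@H](c2ccc(OCc3ccccc3)cc2)[C@H]1[C@H]1C(=O)c2ccc(OCc3ccccc3)cc2O[C@H]1c1ccc(OCc2ccccc2)cc1
F8 | step 7 | meso-3,4-bis[4-(benzyloxy)-2-fluorobenzoyl]-2,5-bis[4-(benzyloxy)phenyl]hexanedioic acid | OC(=O)[C@H](c1ccc(OCc2ccccc2)cc1)[C@H](C(=O)c1ccc(OCc2ccccc2)cc1F)[C@H](C(=O)c1ccc(OCc2ccccc2)cc1F)[C@@H](C(O)=O)c1ccc(OCc2ccccc2)cc1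
F9 | step 7 | meso bis(acyl 3-chlorobenzoyl peroxide) of F8 | O=C(OOC(=O)c1cccc(Cl)c1)[C@H](c1ccc(OCc2ccccc2)cc1)[C@H](C(=O)c1ccc(OCc2ccccc2)cc1F)[C@H](C(=O)c1ccc(OCc2ccccc2)cc1F)[C@@H](C(=O)OOC(=O)c1cccc(Cl)c1)c1ccc(OCc2ccccc2)cc1
F10 | step 7 | meso bis(3-chlorobenzoyl carbonate) of diol 14 | O=C(OC(=O)c1cccc(Cl)c1)O[C@H](c1ccc(OCc2ccccc2)cc1)[C@H](C(=O)c1ccc(OCc2ccccc2)cc1F)[C@H](C(=O)c1ccc(OCc2ccccc2)cc1F)[C@@H](OC(=O)OC(=O)c1cccc(Cl)c1)c1ccc(OCc2ccccc2)cc1
F11 | step 8 | meso bis(trimethylsilyl) ether of diol 14 | C[Si](C)(C)O[C@H](c1ccc(OCc2ccccc2)cc1)[C@H](C(=O)c1ccc(OCc2ccccc2)cc1F)[C@H](C(=O)c1ccc(OCc2ccccc2)cc1F)[C@@H](O[Si](C)(C)C)c1ccc(OCc2ccccc2)cc1
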